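**Plan**

1. Ring A is labelled a1 (bears C7, the quinone methide carbon), a2 (bears ring B, a 4-hydroxyphenyl group), a3 and a4 (both CH), a5 (bears CH2OH) and a6 (bears the arylethynyl group). Its four contiguous carbon substituents next to two CH positions, with a4–H directly beside a5–CH2OH, is the pattern that three alkynes can deliver at once when two of them are bridged by a cleavable Si–O–CH2 unit.
2. Retrosynthesis: the C7=C bond of the quinone methide goes back to a triarylmethanol (loss of water), and one C7–aryl bond is cut to a diaryl ketone plus an aryllithium. The a4–H and free CH2OH are traced to the a4–Si and CH2–O–Si bonds of a benzoxasilole. Ring A is then cut at a2–a3, a4–a5 and a6–a1 into a silyl-ether-tethered diyne and a diaryl ynone.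
3. The diyne is cut at its sp–sp bond (bromoalkyne plus propargyl alcohol) and at the Si–C and Si–O bonds; the ynone is cut at both bonds of its carbonyl carbon (aryl iodide, CO, arylalkyne). One TIPS-protected 4-iodophenol supplies all four oxygenated rings.
4. Forward order: aryl building blocks, 1,3-diyne, silicon tether, ynone. Ring A and the temporary oxasilole arise together in step 8. The fourth aryl group is then added at C7, fluoride removes all silicon, and acid forms the quinone methide.
5. Stereochemistry: the target has no stereocentre and no configured double bond (the quinone methide ring is symmetric about the C7=C axis), so nothing has to be set.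

Key step: step 8

Assumption: the hindered aryl axes around ring A are not treated as stereogenic (the target SMILES has no descriptor). The two oxygenated rings on C7 are identical after deprotection, so either may become the quinone methide ring.

**Route**

Step 1
Reactants: 1 4-iodophenol
Product: 2 (4-iodophenoxy)triisopropylsilane
Conditions: TIPSCl, imidazole, DMF, rt
Reagents that add atoms: chlorotriisopropylsilane, CC(C)[Si](Cl)(C(C)C)C(C)C
Why: Standard silyl ether formation on a phenol; the hindered aryl TIPS ether should survive amine bases, brief methanolysis and organolithiums at low temperature, yet fall to fluoride at the end.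

Step 2
Reactants: 2 (4-iodophenoxy)triisopropylsilane; 3 ethynyltrimethylsilane
Product: 4 triisopropyl{4-[(trimethylsilyl)ethynyl]phenoxy}silane
Conditions: PdCl2(PPh3)2 (cat.), CuI (cat.), Et3N, THF, rt
Reagents that add atoms: none
Why: Sonogashira coupling of an aryl iodide, which undergoes oxidative addition to zerovalent palladium at room temperature and is alkynylated through the acetylide formed with CuI.

Step 3
Reactants: 4 triisopropyl{4-[(trimethylsilyl)ethynyl]phenoxy}silane
Product: 5 (4-ethynylphenoxy)triisopropylsilane
Conditions: K2CO3 (cat.), MeOH/THF, rt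
Reagents that add atoms: none
Why: Base-catalysed methanolysis (protodesilylation) of the alkynyl C–SiMe3 bond is much faster than attack on the hindered aryl O–Si(iPr)3 bond.

Step 4
Reactants: 5 (4-ethynylphenoxy)triisopropylsilane
Product: 6 [4-(bromoethynyl)phenoxy]triisopropylsilane
Conditions: NBS, AgNO3 (cat.), acetone, rt
Reagents that add atoms: N-bromosuccinimide, O=C1CCC(=O)N1Br
Why: Electrophilic bromination of a terminal alkyne through the acetylide formed with AgNO3, a routine way to 1-bromoalkynes that leaves the aryl ring untouched.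

Step 5
Reactants: 6 [4-(bromoethynyl)phenoxy]triisopropylsilane; 7 propargyl alcohol
Product: 8 5-{4-[(triisopropylsilyl)oxy]phenyl}penta-2,4-diyn-1-ol
Conditions: CuCl (cat.), NH2OH·HCl (cat.), n-BuNH2, H2O/CH2Cl2, 0 °C
Reagents that add atoms: none
Why: Cadiot–Chodkiewicz coupling of a bromoalkyne with a terminal alkyne gives the unsymmetrical 1,3-diyne, with hydroxylamine keeping copper monovalent so that oxidative homocoupling is held back.

Step 6
Reactants: 9 ethynylmagnesium bromide; 10 dichlorodiisopropylsilane; 8 5-{4-[(triisopropylsilyl)oxy]phenyl}penta-2,4-diyn-1-ol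
Product: 12 ethynyl(diisopropyl)silyl ether of 5-{4-[(triisopropylsilyl)oxy]phenyl}penta-2,4-diyn-1-ol, via chloro(ethynyl)diisopropylsilane 11 (not isolated)
Conditions: 9 (1 equiv), 10 (1 equiv), THF, 0 °C → rt; then 8 (0.8 equiv), Et3N, DMAP (cat.), rt
Reagents that add atoms: none
Why: Two successive nucleophilic substitutions at silicon, in which the isopropyl groups slow a second alkynylation of the dichlorosilane and the remaining Si–Cl bond then silylates the primary alcohol to a chromatography-stable diisopropylsilyl ether.

Step 7
Reactants: 2 (4-iodophenoxy)triisopropylsilane; 5 (4-ethynylphenoxy)triisopropylsilane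
Product: 13 1,3-bis{4-[(triisopropylsilyl)oxy]phenyl}prop-2-yn-1-one
Conditions: PdCl2(PPh3)2 (cat.), Et3N, CO (1 atm), THF, rt
Reagents that add atoms: carbon monoxide, [C-]#[O+]
Why: Carbonylative Sonogashira coupling, in which CO insertion into the electron-rich arylpalladium iodide is faster than direct alkynylation at room temperature, so the aroylpalladium intermediate is what couples with the alkyne.

Step 8
Reactants: 12 ethynyl(diisopropyl)silyl ether of 5-{4-[(triisopropylsilyl)oxy]phenyl}penta-2,4-diyn-1-ol; 13 1,3-bis{4-[(triisopropylsilyl)oxy]phenyl}prop-2-yn-1-one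
Product: 14 {1,1-diisopropyl-6-[4-(triisopropylsilyloxy)phenyl]-4-{[4-(triisopropylsilyloxy)phenyl]ethynyl}-1,3-dihydro-2,1-benzoxasilol-5-yl}[4-(triisopropylsilyloxy)phenyl]methanone (ring A fused to the oxasilole: Si on a4, O–CH2 on a5, arylethynyl on a6, aroyl on a1, ring B on a2, H on a3)
Conditions: [Rh(cod)2]BF4 (5 mol %), rac-BINAP (5 mol %), H2 then argon, CH2Cl2, rt, slow addition of 12 to 13 (1.5 equiv)
Reagents that add atoms: none
Why: Oxidative cyclization of the two tethered alkynes of 12 (the ethynylsilane and the propargylic alkyne, linked through Si–O–CH2) on the cationic monovalent rhodium centre of [Rh(cod)2]BF4/BINAP should give a rhodacyclopentadiene of trivalent rhodium in which a4–a5 is already made; ynone 13 then inserts and reductive elimination forms a2–a3 and a6–a1. The closest known reaction is the cross-cyclotrimerization of tethered 1,6-diynes, silyl-ether-tethered ones included, with electron-poor alkynes under [Rh(cod)2]BF4/BINAP. Ring A closes as a six-membered carbocycle by the metal-templated union of three alkynes, and the five-membered oxasilole closes in the oxidative cyclization, the Si–O–CH2 bridge spanning a4 and a5. No stereocentre is formed, so racemic BINAP suffices. Chemoselectivity rests on the tether, which makes the first C–C bond intramolecular so that the outer alkyne of the 1,3-diyne and homotrimerization are outpaced, helped by slow addition of 12 to an excess of 13. Regioselectivity rests on insertion into the unhindered Rh–C(a3)H bond in the conjugate sense (a3 to the aryl-bearing β-carbon, rhodium to the carbonyl-bearing α-carbon), which places the aroyl carbon a1 beside the alkynyl-bearing a6.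

Step 9
Reactants: 2 (4-iodophenoxy)triisopropylsilane; 14 benzoxasilole ketone
Product: 16 {1,1-diisopropyl-6-[4-(triisopropylsilyloxy)phenyl]-4-{[4-(triisopropylsilyloxy)phenyl]ethynyl}-1,3-dihydro-2,1-benzoxasilol-5-yl}bis[4-(triisopropylsilyloxy)phenyl]methanol, via 4-[(triisopropylsilyl)oxy]phenyllithium 15 (not isolated)
Conditions: 2 (1.5 equiv), t-BuLi (3.0 equiv), Et2O, −78 °C; then 14 in THF, −78 → −20 °C; aq. NH4Cl
Reagents that add atoms: none
Why: Iodine–lithium exchange followed by 1,2-addition of the aryllithium to a non-enolisable diaryl ketone, which should outrun attack at the hindered diisopropylsilicon at low temperature because the linear alkynyl neighbour leaves the carbonyl accessible.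

Step 10
Reactants: 16 benzoxasilole triarylmethanol
Product: 18 selaginellin, 4-[{3-(hydroxymethyl)-6-(4-hydroxyphenyl)-2-[(4-hydroxyphenyl)ethynyl]phenyl}(4-hydroxyphenyl)methylidene]cyclohexa-2,5-dien-1-one, via hexahydroxy triarylmethanol 17 (not isolated)
Conditions: TBAF·3H2O (excess), THF/DMF, 0 °C → 50 °C; then 1 M aq. HCl, rt
Reagents that add atoms: none
Why: Fluoride first strips the four aryl silyl ethers at 0 °C (the resulting phenoxides make the alkyne electron-rich and so resistant to alkoxide addition), then adds to the strained oxasilole silicon so that water protodesilylates the aryl–silicon bond at a4 and the O–Si bond is cleaved to free CH2OH, and acidification ionises the 4-hydroxytrityl alcohol, which loses water to the quinone methide (fuchsone formation).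

**Compound list**

1 | 4-iodophenol | Oc1ccc(I)cc1 | starting material
2 | (4-iodophenoxy)triisopropylsilane | CC(C)[Si](C(C)C)(C(C)C)Oc1ccc(I)cc1 | intermediate
3 | ethynyltrimethylsilane | C#C[Si](C)(C)C | starting material
4 | triisopropyl{4-[(trimethylsilyl)ethynyl]phenoxy}silane | CC(C)[Si](C(C)C)(C(C)C)Oc1ccc(cc1)C#C[Si](C)(C)C | intermediate
5 | (4-ethynylphenoxy)triisopropylsilane | CC(C)[Si](C(C)C)(C(C)C)Oc1ccc(cc1)C#C | intermediate
6 | [4-(bromoethynyl)phenoxy]triisopropylsilane | CC(C)[Si](C(C)C)(C(C)C)Oc1ccc(cc1)C#CBr | intermediate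
7 | propargyl alcohol | C#CCO | starting material
8 | 5-{4-[(triisopropylsilyl)oxy]phenyl}penta-2,4-diyn-1-ol | OCC#CC#Cc1ccc(O[Si](C(C)C)(C(C)C)C(C)C)cc1 | intermediate
9 | ethynylmagnesium bromide (THF solution) | C#C[Mg]Br | starting material
10 | dichlorodiisopropylsilane | CC(C)[Si](Cl)(Cl)C(C)C | starting material
11 | chloro(ethynyl)diisopropylsilane | C#C[Si](Cl)(C(C)C)C(C)C | intermediate
12 | ethynyl(diisopropyl)silyl ether of 5-{4-[(triisopropylsilyl)oxy]phenyl}penta-2,4-diyn-1-ol | C#C[Si](C(C)C)(C(C)C)OCC#CC#Cc1ccc(O[Si](C(C)C)(C(C)C)C(C)C)cc1 | intermediate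
13 | 1,3-bis{4-[(triisopropylsilyl)oxy]phenyl}prop-2-yn-1-one | CC(C)[Si](C(C)C)(C(C)C)Oc1ccc(cc1)C#CC(=O)c1ccc(O[Si](C(C)C)(C(C)C)C(C)C)cc1 | intermediate
14 | benzoxasilole-fused ring A ketone (name as in step 8) | CC(C)[Si]1(C(C)C)OCc2c1cc(-c1ccc(O[Si](C(C)C)(C(C)C)C(C)C)cc1)c(C(=O)c1ccc(O[Si](C(C)C)(C(C)C)C(C)C)cc1)c2C#Cc1ccc(O[Si](C(C)C)(C(C)C)C(C)C)cc1 | intermediate
15 | 4-[(triisopropylsilyl)oxy]phenyllithium | [Li]c1ccc(O[Si](C(C)C)(C(C)C)C(C)C)cc1 | intermediate
16 | benzoxasilole-fused triarylmethanol (name as in step 9) | CC(C)[Si]1(C(C)C)OCc2c1cc(-c1ccc(O[Si](C(C)C)(C(C)C)C(C)C)cc1)c(C(O)(c1ccc(O[Si](C(C)C)(C(C)C)C(C)C)cc1)c1ccc(O[Si](C(C)C)(C(C)C)C(C)C)cc1)c2C#Cc1ccc(O[Si](C(C)C)(C(C)C)C(C)C)cc1 | intermediate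
17 | {3-(hydroxymethyl)-6-(4-hydroxyphenyl)-2-[(4-hydroxyphenyl)ethynyl]phenyl}bis(4-hydroxyphenyl)methanol | OCc1ccc(-c2ccc(O)cc2)c(C(O)(c2ccc(O)cc2)c2ccc(O)cc2)c1C#Cc1ccc(O)cc1 | intermediate
18 | selaginellin | O=C1C=CC(=C(c2ccc(O)cc2)c2c(-c3ccc(O)cc3)ccc(CO)c2C#Cc2ccc(O)cc2)C=C1 | target

**Step count and risks**

Total steps: 10. Longest linear sequence: 9 steps (steps 1, 2, 3, 4, 5, 6, 8, 9, 10); step 7 is a convergent branch from 2 and 5.

The three steps most likely to fail:

Step 8. The ynone may insert in the opposite orientation, because aryl and aroyl differ little in size, or the diyne may cyclotrimerize with itself or through its outer alkyne. The fallback replaces the aroyl group by a small ester, so that size and polarization point the same way. It sets out from 5 and 12. Deprotonation of 5 with n-BuLi and acylation with methyl chloroformate would give methyl 3-{4-[(triisopropylsilyl)oxy]phenyl}prop-2-ynoate F1. Cocyclization of 12 with F1 under [Rh(cod)2]BF4/BINAP would give methyl 1,1-diisopropyl-6-[4-(triisopropylsilyloxy)phenyl]-4-{[4-(triisopropylsilyloxy)phenyl]ethynyl}-1,3-dihydro-2,1-benzoxasilole-5-carboxylate F2, with the ester carbon at a1 beside the alkynyl group. Treating F2 with at least two equivalents of 15 (double addition to the ester, the first equivalent giving 14 in the flask) comes back to the route at 16.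

Step 10. Cleavage of the aryl–silicon bond may be slow on a ring A that carries no electron-withdrawing group, and at the temperature it needs the flanking alkoxides at C7 and CH2O may add to the alkyne. The fallback moves silicon removal ahead of the aryllithium addition, where the para carbonyl group activates the aryl–silicon bond. It sets out from 14. TBAF in THF at 0 °C would cleave the three aryl silyl ethers and the oxasilole to give [3-(hydroxymethyl)-6-(4-hydroxyphenyl)-2-[(4-hydroxyphenyl)ethynyl]phenyl](4-hydroxyphenyl)methanone F3. TBSCl and imidazole in DMF would convert F3 into its tetrakis(tert-butyldimethylsilyl) ether F4. Addition of 15 at −78 °C would give the corresponding silyl-protected triarylmethanol F5. Only O–Si bonds then remain, so TBAF buffered with AcOH at 0 °C to rt would give 17, where the fallback comes back to the route, and dilute acid would take it to 18.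

Step 6. The dichlorosilane may be alkynylated twice, which leaves unreacted dichlorosilane that would bridge two molecules of 8, and the chlorosilane may hydrolyse before the alcohol is added. The fallback uses an isolable hydrosilane in place of the one-flask chlorosilane. It sets out from 9. Reaction of 9 with chlorodiisopropylsilane would give distillable ethynyldiisopropylsilane F6. NBS in CH2Cl2 at 0 °C would convert the Si–H bond into Si–Br, giving bromo(ethynyl)diisopropylsilane F7. Adding 8 with Et3N and DMAP (cat.) comes back to the route at 12.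

**Further compounds**

F1 | step 8 | methyl 3-{4-[(triisopropylsilyl)oxy]phenyl}prop-2-ynoate | COC(=O)C#Cc1ccc(O[Si](C(C)C)(C(C)C)C(C)C)cc1
F2 | step 8 | methyl 1,1-diisopropyl-6-[4-(triisopropylsilyloxy)phenyl]-4-{[4-(triisopropylsilyloxy)phenyl]ethynyl}-1,3-dihydro-2,1-benzoxasilole-5-carboxylate | COC(=O)c1c(-c2ccc(O[Si](C(C)C)(C(C)C)C(C)C)cc2)cc2c(CO[Si]2(C(C)C)C(C)C)c1C#Cc1ccc(O[Si](C(C)C)(C(C)C)C(C)C)cc1
F3 | step 10 | [3-(hydroxymethyl)-6-(4-hydroxyphenyl)-2-[(4-hydroxyphenyl)ethynyl]phenyl](4-hydroxyphenyl)methanone | O=C(c1ccc(O)cc1)c1c(-c2ccc(O)cc2)ccc(CO)c1C#Cc1ccc(O)cc1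
F4 | step 10 | tetrakis(tert-butyldimethylsilyl) ether of F3 | CC(C)(C)[Si](C)(C)OCc1ccc(-c2ccc(O[Si](C)(C)C(C)(C)C)cc2)c(C(=O)c2ccc(O[Si](C)(C)C(C)(C)C)cc2)c1C#Cc1ccc(O[Si](C)(C)C(C)(C)C)cc1
F5 | step 10 | silyl-protected triarylmethanol from F4 and 15 | CC(C)(C)[Si](C)(C)OCc1ccc(-c2ccc(O[Si](C)(C)C(C)(C)C)cc2)c(C(O)(c2ccc(O[Si](C)(C)C(C)(C)C)cc2)c2ccc(O[Si](C(C)C)(C(C)C)C(C)C)cc2)c1C#Cc1ccc(O[Si](C)(C)C(C)(C)C)cc1
F6 | step 6 | ethynyldiisopropylsilane | C#C[SiH](C(C)C)C(C)C
F7 | step 6 | bromo(ethynyl)diisopropylsilane | C#C[Si](Br)(C(C)C)C(C)C
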